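**Retrosynthetic overview**

- The route rests on the O1–C2–C3 unit of the dihydrofuran ring (ring B). C2 (carrying the trimethoxyphenyl ring C) and C3 (carrying methyl) are the former C2=C3 bond of a benzofuran, and the trans aryl/methyl pair is what an anti addition gives when an aryl group migrates from boron to C2 while a carbon electrophile arrives at C3.
- Disconnections, backwards: C5–propenyl (Suzuki–Miyaura on a C5 chloride); C3–CH3 from C3–allyl (alkene cleavage, then decarbonylation); C2–H from C2–B (protodeboronation with retention); C2–C1' and C3–CH2 together from a benzofuran-2-yl boronate complex and a chiral π-allylpalladium cation.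
- Ring order: ring A is bought as 4-chloro-2-methoxyphenol; ring B is closed early as an aromatic furan and dearomatised in the key step; ring C arrives on boron.

Key step: step 3

Assumption: the sense of induction of the chiral palladium catalyst on a benzofuran-2-yl boronate cannot be derived with certainty, so the BINAP enantiomer that furnishes 10 is the one used, and the first run settles the choice.
Assumption: the trimethoxyphenyl pinacol boronate, allyl acetate and the (E)-propenyl pinacol boronate are taken as catalogue compounds; positions are numbered as in 2,3-dihydrobenzofuran (O1, C2, C3, C3a, C4–C7, C7a).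

**Route**

Step 1
Reactants: 1 4-chloro-2-methoxyphenol; 2 bromoacetaldehyde diethyl acetal
Product: 3 4-chloro-1-(2,2-diethoxyethoxy)-2-methoxybenzene
Conditions: K2CO3, KI (cat.), DMF, 110 °C
Reagents that add atoms: none
Why: Williamson ether synthesis, the phenoxide displacing the primary bromide while the acetal is inert to base.

Step 2
Reactants: 3 4-chloro-1-(2,2-diethoxyethoxy)-2-methoxybenzene
Product: 5 5-chloro-7-methoxybenzofuran, via 3-ethoxy-2,3-dihydrobenzofuran 4 (not isolated)
Conditions: polyphosphoric acid, PhCl, 110 °C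
Reagents that add atoms: none
Why: Acid-mediated cyclodehydration of an aryloxyacetaldehyde acetal, in which the oxocarbenium ion alkylates the only free position ortho to the ether oxygen (intramolecular Friedel–Crafts reaction) to give 4 and loss of a second ethanol aromatises the furan, so only one regioisomer can form.

Step 3
Reactants: 5 5-chloro-7-methoxybenzofuran; 6 4,4,5,5-tetramethyl-2-(3,4,5-trimethoxyphenyl)-1,3,2-dioxaborolane; 7 allyl acetate
Product: 10 2-[(2R,3R)-3-allyl-5-chloro-7-methoxy-2-(3,4,5-trimethoxyphenyl)-2,3-dihydrobenzofuran-2-yl]-4,4,5,5-tetramethyl-1,3,2-dioxaborolane, via 2-lithiobenzofuran 8 (not isolated), via lithium boronate complex 9 (not isolated)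
Conditions: n-BuLi, THF, −78 °C; then 6, −78 °C to rt; then 7, Pd2(dba)3 (2.5 mol %), BINAP (6 mol %, whichever enantiomer leads to the 2R,3R series), THF, rt; non-oxidative work-up
Reagents that add atoms: none
Why: Proposed new method: C2 lithiation and addition to the boronic ester give the tetracoordinate boronate 9, whose C2=C3 enol-ether π bond is made nucleophilic at C3 by the B–C2 bond; outer-sphere attack of C3 on the cationic (BINAP)Pd(η3-allyl) complex, formed from 7 and zerovalent palladium, is coupled to a 1,2-shift of the trimethoxyphenyl group from boron to C2, which dearomatises the furan ring. The closest known reaction type is the palladium-catalysed enantioselective three-component allylation of indol-2-yl boronate complexes, together with electrophile-triggered 1,2-migrations of furan-2-yl boronates; a benzofuran-2-yl boronate has not been used in this way. No ring is closed: the step forms the C3–CH2 and C2–C1' bonds on the existing ring B. C3 is set by the chiral bisphosphine, which lets the allyl terminus reach one face of the planar boronate, and C2 follows from C3 because the aryl group migrates antiperiplanar to the incoming electrophile, so aryl and allyl end up trans and boron cis to allyl. The step needs C3 attack to win over boron-to-palladium transmetalation (which would allylate C2) and over insertion into the C5–Cl bond; the chelating bisphosphine leaves no free site on palladium for transmetalation, and an aryl chloride is inert to n-BuLi at −78 °C and to zerovalent palladium/BINAP at rt.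

Step 4
Reactants: 10 2-[(2R,3R)-3-allyl-5-chloro-7-methoxy-2-(3,4,5-trimethoxyphenyl)-2,3-dihydrobenzofuran-2-yl]-4,4,5,5-tetramethyl-1,3,2-dioxaborolane
Product: 11 (2R,3R)-3-allyl-5-chloro-7-methoxy-2-(3,4,5-trimethoxyphenyl)-2,3-dihydrobenzofuran
Conditions: Bu4NF·3H2O, toluene, 45 °C
Reagents that add atoms: none
Why: Fluoride-promoted protodeboronation of a tertiary benzylic boronic ester, in which the fluoride ate complex is protonated by water on the face that carried boron, so the C2–H centre is set with retention and the aryl group stays trans to allyl (fluoride acts as promoter and is not consumed).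

Step 5
Reactants: 11 (2R,3R)-3-allyl-5-chloro-7-methoxy-2-(3,4,5-trimethoxyphenyl)-2,3-dihydrobenzofuran
Product: 13 2-[(2R,3R)-5-chloro-7-methoxy-2-(3,4,5-trimethoxyphenyl)-2,3-dihydrobenzofuran-3-yl]acetaldehyde, via vicinal diol 12 (not isolated)
Conditions: OsO4 (2 mol %), NaIO4, 2,6-lutidine, dioxane/H2O, rt
Reagents that add atoms: osmium tetroxide, O=[Os](=O)(=O)=O (transfers the oxygen atoms, catalytic); sodium periodate, [Na+].[O-]I(=O)(=O)=O (re-supplies that oxygen)
Why: Lemieux–Johnson oxidation, dihydroxylation of the only alkene followed by periodate cleavage of diol 12, which leaves the aryl ethers, the aryl chloride and the two ring stereocentres (neither is α to the new carbonyl) untouched.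

Step 6
Reactants: 13 2-[(2R,3R)-5-chloro-7-methoxy-2-(3,4,5-trimethoxyphenyl)-2,3-dihydrobenzofuran-3-yl]acetaldehyde
Product: 14 (2R,3R)-5-chloro-7-methoxy-3-methyl-2-(3,4,5-trimethoxyphenyl)-2,3-dihydrobenzofuran
Conditions: RhCl(PPh3)3 (1.1 equiv), degassed toluene, reflux
Reagents that add atoms: none
Why: Tsuji–Wilkinson decarbonylation (aldehyde C–H addition to monovalent rhodium, CO de-insertion, C–H reductive elimination), which turns the primary CH2–CHO into CH3 without touching C3 or the aryl chloride.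

Step 7
Reactants: 14 (2R,3R)-5-chloro-7-methoxy-3-methyl-2-(3,4,5-trimethoxyphenyl)-2,3-dihydrobenzofuran; 15 (E)-4,4,5,5-tetramethyl-2-(prop-1-enyl)-1,3,2-dioxaborolane
Product: 16 (2R,3R)-7-methoxy-3-methyl-5-[(E)-prop-1-enyl]-2-(3,4,5-trimethoxyphenyl)-2,3-dihydrobenzofuran
Conditions: Pd(OAc)2 (3 mol %), SPhos (6 mol %), K3PO4, toluene/H2O, 90 °C
Reagents that add atoms: none
Why: Suzuki–Miyaura coupling of an electron-rich aryl chloride, made feasible by the dialkylbiarylphosphine ligand, with transfer of the alkenyl group under retention of the E geometry and no effect on the sp3 stereocentres.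

**Compound list**

1 | 4-chloro-2-methoxyphenol | COc1cc(Cl)ccc1O | starting material
2 | bromoacetaldehyde diethyl acetal | CCOC(CBr)OCC | starting material
3 | 4-chloro-1-(2,2-diethoxyethoxy)-2-methoxybenzene | CCOC(COc1ccc(Cl)cc1OC)OCC | intermediate
4 | 5-chloro-3-ethoxy-7-methoxy-2,3-dihydrobenzofuran (racemic, not isolated) | CCOC1COc2c(OC)cc(Cl)cc21 | intermediate
5 | 5-chloro-7-methoxybenzofuran | COc1cc(Cl)cc2ccoc12 | intermediate
6 | 4,4,5,5-tetramethyl-2-(3,4,5-trimethoxyphenyl)-1,3,2-dioxaborolane | COc1cc(cc(OC)c1OC)B1OC(C)(C)C(C)(C)O1 | starting material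
7 | allyl acetate | CC(=O)OCC=C | starting material
8 | 5-chloro-2-lithio-7-methoxybenzofuran (not isolated) | COc1cc(Cl)cc2cc([Li])oc12 | intermediate
9 | lithium (5-chloro-7-methoxybenzofuran-2-yl)(pinacolato)(3,4,5-trimethoxyphenyl)borate (not isolated) | [Li+].COc1cc(Cl)cc2cc(oc12)[B-]1(OC(C)(C)C(C)(C)O1)c1cc(OC)c(OC)c(OC)c1 | intermediate
10 | 2-[(2R,3R)-3-allyl-5-chloro-7-methoxy-2-(3,4,5-trimethoxyphenyl)-2,3-dihydrobenzofuran-2-yl]-4,4,5,5-tetramethyl-1,3,2-dioxaborolane (allyl trans to aryl, cis to boron) | Clc1cc(OC)c2c(c1)[C@@H](CC=C)[C@](B1OC(C)(C)C(C)(C)O1)(c1cc(OC)c(OC)c(OC)c1)O2 | intermediate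
11 | (2R,3R)-3-allyl-5-chloro-7-methoxy-2-(3,4,5-trimethoxyphenyl)-2,3-dihydrobenzofuran | Clc1cc(OC)c2c(c1)[C@@H](CC=C)[C@H](c1cc(OC)c(OC)c(OC)c1)O2 | intermediate
12 | 3-[(2R,3R)-5-chloro-7-methoxy-2-(3,4,5-trimethoxyphenyl)-2,3-dihydrobenzofuran-3-yl]propane-1,2-diol (both carbinol epimers, not isolated) | Clc1cc(OC)c2c(c1)[C@@H](CC(O)CO)[C@H](c1cc(OC)c(OC)c(OC)c1)O2 | intermediate
13 | 2-[(2R,3R)-5-chloro-7-methoxy-2-(3,4,5-trimethoxyphenyl)-2,3-dihydrobenzofuran-3-yl]acetaldehyde | Clc1cc(OC)c2c(c1)[C@@H](CC=O)[C@H](c1cc(OC)c(OC)c(OC)c1)O2 | intermediate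
14 | (2R,3R)-5-chloro-7-methoxy-3-methyl-2-(3,4,5-trimethoxyphenyl)-2,3-dihydrobenzofuran | Clc1cc(OC)c2c(c1)[C@@H](C)[C@H](c1cc(OC)c(OC)c(OC)c1)O2 | intermediate
15 | (E)-4,4,5,5-tetramethyl-2-(prop-1-enyl)-1,3,2-dioxaborolane | C/C=C/B1OC(C)(C)C(C)(C)O1 | starting material
16 | (2R,3R)-7-methoxy-3-methyl-5-[(E)-prop-1-enyl]-2-(3,4,5-trimethoxyphenyl)-2,3-dihydrobenzofuran | C/C=C/c1cc(OC)c2c(c1)[C@@H](C)[C@H](c1cc(OC)c(OC)c(OC)c1)O2 | target

**Step count**

Total steps: 7. Longest linear sequence: 7 steps (1 to 16); compounds 2, 6, 7 and 15 are bought.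

**Steps most likely to fail**

1. Step 3 (proposed new method). The boronate may transmetalate to palladium and be allylated at C2 instead of attacking through C3, or the outer-sphere attack may show poor facial selectivity. The fallback uses a known enantioselective carbene C–H insertion; it sets out from 1 and comes back at 14, so steps 2 to 6 are not needed.
   - ortho-Iodination of 1 (N-iodosuccinimide, TsOH cat., MeCN) should give 4-chloro-2-iodo-6-methoxyphenol F1.
   - O-Alkylation with 3,4,5-trimethoxybenzyl chloride (K2CO3, DMF) should give 5-chloro-1-iodo-3-methoxy-2-[(3,4,5-trimethoxybenzyl)oxy]benzene F2.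
   - Palladium-catalysed coupling of the C–I bond with ethyl diazoacetate (Pd(PPh3)4, Ag2CO3, Et3N, toluene, rt) should give ethyl 2-diazo-2-{5-chloro-3-methoxy-2-[(3,4,5-trimethoxybenzyl)oxy]phenyl}acetate F3.
   - Intramolecular insertion of the rhodium carbene into the benzylic ether C–H bond, with the enantiomer of dirhodium tetrakis(N-phthaloyl-tert-leucinate) that gives the (2R) series (written as Rh2(S-PTTL)4, toluene, −60 °C), should give the cis ester ethyl (2R,3S)-5-chloro-7-methoxy-2-(3,4,5-trimethoxyphenyl)-2,3-dihydrobenzofuran-3-carboxylate F4.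
   - Epimerisation at C3 (NaOEt, EtOH) should give the trans ester ethyl (2R,3R)-5-chloro-7-methoxy-2-(3,4,5-trimethoxyphenyl)-2,3-dihydrobenzofuran-3-carboxylate F5.
   - Reduction (LiAlH4, THF, 0 °C) should give [(2R,3S)-5-chloro-7-methoxy-2-(3,4,5-trimethoxyphenyl)-2,3-dihydrobenzofuran-3-yl]methanol F6.
   - Tosylation (TsCl, pyridine) should give [(2R,3S)-5-chloro-7-methoxy-2-(3,4,5-trimethoxyphenyl)-2,3-dihydrobenzofuran-3-yl]methyl 4-methylbenzenesulfonate F7, and hydride displacement (LiBHEt3, THF) should give 14.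

2. Step 4. Configuration at C2 may be lost during C–B protonolysis, or the fluoride ate complex may expel the phenoxide and open ring B. The fallback sets out from 10 and comes back at 11; it replaces retentive protonolysis by oxidation, reduction and thermodynamically controlled ring closure.
   - Oxidation of the C–B bond (NaBO3·4H2O, THF/H2O, 0 °C) should give the hemiketal (2R,3R)-3-allyl-5-chloro-7-methoxy-2-(3,4,5-trimethoxyphenyl)-2,3-dihydrobenzofuran-2-ol F8, in ring–chain equilibrium with its hydroxy ketone form.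
   - Luche reduction of the keto form (NaBH4, CeCl3·7H2O, MeOH, −40 °C, to spare the α-aryl centre) should give 4-chloro-2-[(2R)-1-hydroxy-1-(3,4,5-trimethoxyphenyl)pent-4-en-2-yl]-6-methoxyphenol F9 as a mixture of carbinol epimers.
   - Acid-mediated cyclodehydration through the benzylic cation (TsOH·H2O cat., CH2Cl2, rt) should re-close ring B with the aryl group trans to the C3 allyl group and return 11.

3. Step 6. The alkylrhodium hydride may undergo β-hydride elimination to the exocyclic alkene, or CO extrusion may stay incomplete at a temperature the substrate tolerates. The fallback sets out from 13 and comes back at 14; it removes the carbon as CO2 by a radical path.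
   - Pinnick oxidation (NaClO2, NaH2PO4, 2-methyl-2-butene, t-BuOH/H2O) should give 2-[(2R,3R)-5-chloro-7-methoxy-2-(3,4,5-trimethoxyphenyl)-2,3-dihydrobenzofuran-3-yl]acetic acid F10.
   - Coupling with 1-hydroxypyridine-2(1H)-thione (DCC, CH2Cl2, dark) should give the Barton ester 2-thioxopyridin-1(2H)-yl 2-[(2R,3R)-5-chloro-7-methoxy-2-(3,4,5-trimethoxyphenyl)-2,3-dihydrobenzofuran-3-yl]acetate F11.
   - Visible-light photolysis in the presence of t-BuSH (Barton reductive decarboxylation) should give 14 through the primary radical.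

Further compounds
F1 | step 3 | 4-chloro-2-iodo-6-methoxyphenol | COc1cc(Cl)cc(I)c1O
F2 | step 3 | 5-chloro-1-iodo-3-methoxy-2-[(3,4,5-trimethoxybenzyl)oxy]benzene | COc1cc(Cl)cc(I)c1OCc1cc(OC)c(OC)c(OC)c1
F3 | step 3 | ethyl 2-diazo-2-{5-chloro-3-methoxy-2-[(3,4,5-trimethoxybenzyl)oxy]phenyl}acetate | CCOC(=O)C(=[N+]=[N-])c1cc(Cl)cc(OC)c1OCc1cc(OC)c(OC)c(OC)c1
F4 | step 3 | ethyl (2R,3S)-5-chloro-7-methoxy-2-(3,4,5-trimethoxyphenyl)-2,3-dihydrobenzofuran-3-carboxylate | Clc1cc(OC)c2c(c1)[C@H](C(=O)OCC)[C@H](c1cc(OC)c(OC)c(OC)c1)O2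
F5 | step 3 | ethyl (2R,3R)-5-chloro-7-methoxy-2-(3,4,5-trimethoxyphenyl)-2,3-dihydrobenzofuran-3-carboxylate | Clc1cc(OC)c2c(c1)[C@@H](C(=O)OCC)[C@H](c1cc(OC)c(OC)c(OC)c1)O2
F6 | step 3 | [(2R,3S)-5-chloro-7-methoxy-2-(3,4,5-trimethoxyphenyl)-2,3-dihydrobenzofuran-3-yl]methanol | Clc1cc(OC)c2c(c1)[C@@H](CO)[C@H](c1cc(OC)c(OC)c(OC)c1)O2
F7 | step 3 | [(2R,3S)-5-chloro-7-methoxy-2-(3,4,5-trimethoxyphenyl)-2,3-dihydrobenzofuran-3-yl]methyl 4-methylbenzenesulfonate | Clc1cc(OC)c2c(c1)[C@@H](COS(=O)(=O)c1ccc(C)cc1)[C@H](c1cc(OC)c(OC)c(OC)c1)O2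
F8 | step 4 | (2R,3R)-3-allyl-5-chloro-7-methoxy-2-(3,4,5-trimethoxyphenyl)-2,3-dihydrobenzofuran-2-ol | Clc1cc(OC)c2c(c1)[C@@H](CC=C)[C@](O)(c1cc(OC)c(OC)c(OC)c1)O2
F9 | step 4 | 4-chloro-2-[(2R)-1-hydroxy-1-(3,4,5-trimethoxyphenyl)pent-4-en-2-yl]-6-methoxyphenol | Clc1cc(OC)c(O)c(c1)[C@@H](CC=C)C(O)c1cc(OC)c(OC)c(OC)c1
F10 | step 6 | 2-[(2R,3R)-5-chloro-7-methoxy-2-(3,4,5-trimethoxyphenyl)-2,3-dihydrobenzofuran-3-yl]acetic acid | Clc1cc(OC)c2c(c1)[C@@H](CC(=O)O)[C@H](c1cc(OC)c(OC)c(OC)c1)O2
F11 | step 6 | 2-thioxopyridin-1(2H)-yl 2-[(2R,3R)-5-chloro-7-methoxy-2-(3,4,5-trimethoxyphenyl)-2,3-dihydrobenzofuran-3-yl]acetate | Clc1cc(OC)c2c(c1)[C@@H](CC(=O)On1ccccc1=S)[C@H](c1cc(OC)c(OC)c(OC)c1)O2
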